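**Retrosynthetic overview**

- The target is taken back to its methyl ester, then to a 5‑O‑(1,1‑dimethylallyl) ether (aromatic Claisen relay O5 → C6), then to the 5‑methoxy ester (BCl3 demethylation next to the C4 carbonyl).
- The benzylic C–phenyl bond comes from a rhodium‑catalysed asymmetric conjugate addition of phenylboronic acid to a C8 E‑acrylate, made by Wittig reaction of a C8 aldehyde; C3 comes from hydrogenation of a 3‑methylidene group anti to the C2 methyl.
- Strategic feature: the pyranone ring is a six‑atom bridge C4a–C4(=O)–C3–C2–O1–C8a across two adjacent carbons of the benzene ring. C4 is therefore carbon monoxide, and C2, C3 and both methyl carbons are buta‑1,2‑diene; one palladium‑catalysed three‑component annulation of an ortho‑iodophenol forms C4a–C4, C4–C3 and O1–C2 and sets C2.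
- The iodophenol comes from 3,5‑dimethoxyphenol by ortho‑iodination and ortho‑formylation; the formyl group, placed next to the still free phenol, later becomes the C8 side chain.
- Ring order: the benzene ring is bought; the pyranone ring is closed in the key step; no other ring is formed.

Key step: step 3

Remark: the annulation substrate is 2‑iodo‑3,5‑dimethoxyphenol carrying a formyl group on its second ortho carbon; the formyl group is a spectator in the key step and fixes C8 before the phenol oxygen becomes O1, so no electrophilic substitution is needed later beside a prenyl group.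

Remark: the ligand hands written in steps 3 and 6 are the expected ones; the sense of induction would be assigned on the first run and the antipodal ligand used if it is opposite.

**Route**

Step 1
Reactants: 1 3,5-dimethoxyphenol
Product: 2 2-iodo-3,5-dimethoxyphenol
Conditions: I2 (1.0 equiv), morpholine (3 equiv), MeOH, 0 °C to rt
Reagents that add atoms: iodine, II
Why: Electrophilic aromatic iodination by the morpholine–iodine complex, which hydrogen-bonds to the phenol and should deliver iodine to the ortho carbon rather than to the para carbon crowded by two methoxy groups, any 4-iodo isomer being removed by chromatography.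

Step 2
Reactants: 2 2-iodo-3,5-dimethoxyphenol
Product: 3 2-hydroxy-3-iodo-4,6-dimethoxybenzaldehyde
Conditions: MgCl2 (2 equiv), Et3N (4 equiv), (CH2O)n, MeCN, reflux; then aq. HCl
Reagents that add atoms: paraformaldehyde (as formaldehyde), C=O
Why: Magnesium-phenoxide-directed ortho-formylation (Casnati–Skattebøl reaction) can enter only the single free ortho position, so the carbon that becomes C8 is fixed while the phenol that becomes O1 is still free.

Step 3
Reactants: 3 2-hydroxy-3-iodo-4,6-dimethoxybenzaldehyde; 4 buta-1,2-diene; 5 carbon monoxide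
Product: 6 (2S)-5,7-dimethoxy-2-methyl-3-methylidene-4-oxo-3,4-dihydro-2H-chromene-8-carbaldehyde
Conditions: Pd(OAc)2 (5 mol %), (R)-DTBM-SEGPHOS (6 mol %), iPr2NEt (1.5 equiv), CO (20 atm), 4 (4 equiv), toluene, 80 °C
Reagents that add atoms: none
Why: Proposed new method: zerovalent palladium inserts into the C–I bond of 3, the hindered ArPd(L2)I takes up CO, and the aroylpalladium adds across buta-1,2-diene with the acyl group on the central carbon, giving a (2-aroylallyl)Pd(L2) complex whose termini are CH2 and CH(CH3). The pyranone ring, the only ring closed, then forms by intramolecular allylic etherification: the neighbouring phenoxide attacks the methyl-bearing terminus from the face opposite palladium, so that C2 and C3 enter the six-membered ring, the CH2 terminus stays as the exocyclic methylene, and the bonds C4a–C4, C4–C3 and O1–C2 are made. The closest known reaction type is the racemic Pd(OAc)2/dppb carbonylative annulation of 2-iodophenols with allenes to 3-methylidenechroman-4-ones; the asymmetric element is taken from palladium-catalysed enantioselective allene heteroannulations and allylic etherifications by phenols. C2 is the only new stereocentre and is set by the chiral bisphosphine: the diastereomeric allyl complexes interconvert by π–σ–π shifts faster than the C–O bond forms, so the ligand pocket decides which face of the methyl-bearing terminus the phenoxide reaches (S wanted). The step needs carbonylation before allene insertion, attack at the substituted terminus and no migration of the double bond to the 2,3-dimethylchromone; CO pressure and the di-ortho-substituted arylpalladium favour the acyl complex, the methyl group stabilises positive charge at its terminus as in the racemic precedent, and the hindered amine is the base under which the racemic products are known to survive. The phenol ortho to iodine is the only internal nucleophile, which fixes the ring oxygen, and the formyl group is a spectator.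

Step 4
Reactants: 6 (2S)-5,7-dimethoxy-2-methyl-3-methylidene-4-oxo-3,4-dihydro-2H-chromene-8-carbaldehyde
Product: 7 (2S,3R)-5,7-dimethoxy-2,3-dimethyl-4-oxo-3,4-dihydro-2H-chromene-8-carbaldehyde (2,3-cis)
Conditions: H2 (1 atm), RhCl(PPh3)3 (5 mol %), toluene–EtOH (1:1), rt
Reagents that add atoms: none
Why: Homogeneous catalytic hydrogenation of the 1,1-disubstituted enone alkene (no double-bond migration to the chromone, aldehyde untouched at room temperature) should deliver hydrogen to the face opposite the C2 methyl, which allylic strain with the exocyclic methylene holds pseudoaxial, so that C3–H ends up trans to C2–CH3 and the two methyl groups cis (3R).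

Step 5
Reactants: 7 (2S,3R)-5,7-dimethoxy-2,3-dimethyl-4-oxo-3,4-dihydro-2H-chromene-8-carbaldehyde
Product: 8 methyl (2E)-3-[(2S,3R)-5,7-dimethoxy-2,3-dimethyl-4-oxo-3,4-dihydro-2H-chromen-8-yl]prop-2-enoate
Conditions: Ph3P=CHCO2Me (1.5 equiv), toluene, 90 °C
Reagents that add atoms: methyl (triphenylphosphoranylidene)acetate, COC(=O)C=P(c1ccccc1)(c1ccccc1)c1ccccc1
Why: Wittig olefination with a stabilised ylide gives the E-acrylate without added base, so the epimerisable cis C3 centre is not put at risk.

Step 6
Reactants: 8 methyl (2E)-3-[(2S,3R)-5,7-dimethoxy-2,3-dimethyl-4-oxo-3,4-dihydro-2H-chromen-8-yl]prop-2-enoate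
Product: 9 methyl (3R)-3-[(2S,3R)-5,7-dimethoxy-2,3-dimethyl-4-oxo-3,4-dihydro-2H-chromen-8-yl]-3-phenylpropanoate
Conditions: PhB(OH)2 (4 equiv), [Rh(OH)((S)-binap)]2 (3 mol % Rh), dioxane–H2O (10:1), 60 °C
Reagents that add atoms: phenylboronic acid, OB(O)c1ccccc1
Why: Hayashi–Miyaura rhodium-catalysed asymmetric conjugate addition of an arylboronic acid to a β-aryl acrylate, in which the BINAP-bound phenylrhodium adds to one face of the E-alkene (the α-si face is expected for the (S) ligand, which makes the benzylic centre R) and the base-free hydroxo catalyst spares C3.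

Step 7
Reactants: 9 methyl (3R)-3-[(2S,3R)-5,7-dimethoxy-2,3-dimethyl-4-oxo-3,4-dihydro-2H-chromen-8-yl]-3-phenylpropanoate
Product: 11 methyl (3R)-3-[(2S,3R)-5-hydroxy-7-methoxy-2,3-dimethyl-4-oxo-3,4-dihydro-2H-chromen-8-yl]-3-phenylpropanoate, via dichloroboryl chelate 10 (not isolated)
Conditions: BCl3 (2.5 equiv), CH2Cl2, −78 to 0 °C; then H2O
Reagents that add atoms: none
Why: Chelation-assisted aryl methyl ether cleavage, in which BCl3 bound to the C4 carbonyl removes only the peri 5-O-methyl group because neither the 7-methoxy group nor the methyl ester has such a neighbouring carbonyl.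

Step 8
Reactants: 11 methyl (3R)-3-[(2S,3R)-5-hydroxy-7-methoxy-2,3-dimethyl-4-oxo-3,4-dihydro-2H-chromen-8-yl]-3-phenylpropanoate
Product: 12 methyl (3R)-3-[(2S,3R)-7-methoxy-2,3-dimethyl-5-(2-methylbut-3-en-2-yloxy)-4-oxo-3,4-dihydro-2H-chromen-8-yl]-3-phenylpropanoate
Conditions: tert-butyl 2-methylbut-3-en-2-yl carbonate (2 equiv), Pd(PPh3)4 (5 mol %), THF, 0 °C
Reagents that add atoms: tert-butyl 2-methylbut-3-en-2-yl carbonate, CC(C)(C)OC(=O)OC(C)(C)C=C
Why: Decarboxylative Tsuji–Trost O-allylation, in which the tert-butoxide set free is quenched at once by the phenol and the phenoxide attacks the 1,1-dimethylallylpalladium complex at its tertiary terminus under kinetic control at low temperature.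

Step 9
Reactants: 12 methyl (3R)-3-[(2S,3R)-7-methoxy-2,3-dimethyl-5-(2-methylbut-3-en-2-yloxy)-4-oxo-3,4-dihydro-2H-chromen-8-yl]-3-phenylpropanoate
Product: 14 methyl (3R)-3-[(2S,3R)-5-hydroxy-7-methoxy-2,3-dimethyl-6-(3-methylbut-2-en-1-yl)-4-oxo-3,4-dihydro-2H-chromen-8-yl]-3-phenylpropanoate, via ortho-dienone 13 (not isolated)
Conditions: toluene (degassed), 110 °C, sealed tube
Reagents that add atoms: none
Why: Aromatic Claisen [3,3] rearrangement to C6, the only ortho carbon that bears hydrogen, inverts the allyl unit to the 3-methylbut-2-enyl group and enolisation of the dienone restores the hydrogen-bonded 5-phenol; C8 is substituted, so no para migration can follow.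

Step 10
Reactants: 14 methyl (3R)-3-[(2S,3R)-5-hydroxy-7-methoxy-2,3-dimethyl-6-(3-methylbut-2-en-1-yl)-4-oxo-3,4-dihydro-2H-chromen-8-yl]-3-phenylpropanoate
Product: 16 (3R)-3-[(2S,3R)-5-hydroxy-7-methoxy-2,3-dimethyl-6-(3-methylbut-2-en-1-yl)-4-oxo-3,4-dihydro-2H-chromen-8-yl]-3-phenylpropanoic acid, via trimethylstannyl ester 15 (not isolated)
Conditions: Me3SnOH (5 equiv), ClCH2CH2Cl, 70 °C; then 5% aq. HCl
Reagents that add atoms: trimethyltin hydroxide, C[Sn](C)(C)O
Why: Near-neutral methyl ester hydrolysis by trimethyltin hydroxide (acyl–oxygen cleavage) avoids both the hydroxide conditions that would epimerise the cis C3 centre and the strong acid that would cyclise the ortho-prenyl phenol.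

**Compound list**

1 | 3,5-dimethoxyphenol | COc1cc(O)cc(OC)c1 | starting material
2 | 2-iodo-3,5-dimethoxyphenol | COc1cc(O)c(I)c(OC)c1 | intermediate
3 | 2-hydroxy-3-iodo-4,6-dimethoxybenzaldehyde | O=Cc1c(O)c(I)c(OC)cc1OC | intermediate
4 | buta-1,2-diene | CC=C=C | starting material
5 | carbon monoxide | [C-]#[O+] | starting material
6 | (2S)-5,7-dimethoxy-2-methyl-3-methylidene-4-oxo-3,4-dihydro-2H-chromene-8-carbaldehyde | COc1cc(OC)c2c(c1C=O)O[C@@H](C)C(=C)C2=O | intermediate
7 | (2S,3R)-5,7-dimethoxy-2,3-dimethyl-4-oxo-3,4-dihydro-2H-chromene-8-carbaldehyde | COc1cc(OC)c2c(c1C=O)O[C@@H](C)[C@@H](C)C2=O | intermediate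
8 | methyl (2E)-3-[(2S,3R)-5,7-dimethoxy-2,3-dimethyl-4-oxo-3,4-dihydro-2H-chromen-8-yl]prop-2-enoate | COC(=O)/C=C/c1c(OC)cc(OC)c2c1O[C@@H](C)[C@@H](C)C2=O | intermediate
9 | methyl (3R)-3-[(2S,3R)-5,7-dimethoxy-2,3-dimethyl-4-oxo-3,4-dihydro-2H-chromen-8-yl]-3-phenylpropanoate | COc1cc(OC)c2c(c1[C@H](CC(=O)OC)c1ccccc1)O[C@@H](C)[C@@H](C)C2=O | intermediate
10 | methyl (3R)-3-[(2S,3R)-5-(dichloroboranyloxy)-7-methoxy-2,3-dimethyl-4-oxo-3,4-dihydro-2H-chromen-8-yl]-3-phenylpropanoate (boron chelated to the C4 carbonyl) | COc1cc(OB(Cl)Cl)c2c(c1[C@H](CC(=O)OC)c1ccccc1)O[C@@H](C)[C@@H](C)C2=O | intermediate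
11 | methyl (3R)-3-[(2S,3R)-5-hydroxy-7-methoxy-2,3-dimethyl-4-oxo-3,4-dihydro-2H-chromen-8-yl]-3-phenylpropanoate | COc1cc(O)c2c(c1[C@H](CC(=O)OC)c1ccccc1)O[C@@H](C)[C@@H](C)C2=O | intermediate
12 | methyl (3R)-3-[(2S,3R)-7-methoxy-2,3-dimethyl-5-(2-methylbut-3-en-2-yloxy)-4-oxo-3,4-dihydro-2H-chromen-8-yl]-3-phenylpropanoate | COc1cc(OC(C)(C)C=C)c2c(c1[C@H](CC(=O)OC)c1ccccc1)O[C@@H](C)[C@@H](C)C2=O | intermediate
13 | methyl (3R)-3-[(2S,3R)-7-methoxy-2,3-dimethyl-6-(3-methylbut-2-en-1-yl)-4,5-dioxo-3,4,5,6-tetrahydro-2H-chromen-8-yl]-3-phenylpropanoate (ortho-dienone, both C6 epimers) | COC1=C([C@H](CC(=O)OC)c3ccccc3)C2=C(C(=O)C1CC=C(C)C)C(=O)[C@H](C)[C@H](C)O2 | intermediate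
14 | methyl (3R)-3-[(2S,3R)-5-hydroxy-7-methoxy-2,3-dimethyl-6-(3-methylbut-2-en-1-yl)-4-oxo-3,4-dihydro-2H-chromen-8-yl]-3-phenylpropanoate | COc1c(CC=C(C)C)c(O)c2c(c1[C@H](CC(=O)OC)c1ccccc1)O[C@@H](C)[C@@H](C)C2=O | intermediate
15 | trimethylstannyl (3R)-3-[(2S,3R)-5-hydroxy-7-methoxy-2,3-dimethyl-6-(3-methylbut-2-en-1-yl)-4-oxo-3,4-dihydro-2H-chromen-8-yl]-3-phenylpropanoate | COc1c(CC=C(C)C)c(O)c2c(c1[C@H](CC(=O)O[Sn](C)(C)C)c1ccccc1)O[C@@H](C)[C@@H](C)C2=O | intermediate
16 | (3R)-3-[(2S,3R)-5-hydroxy-7-methoxy-2,3-dimethyl-6-(3-methylbut-2-en-1-yl)-4-oxo-3,4-dihydro-2H-chromen-8-yl]-3-phenylpropanoic acid (CNP0172137.1) | COc1c(CC=C(C)C)c(O)c2c(c1[C@H](CC(=O)O)c1ccccc1)O[C@@H](C)[C@@H](C)C2=O | target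

**Step count and risks**

Total step count: 10. Longest linear sequence: 10 steps (1 to 16).

Steps most likely to fail:

1. Step 3 (the proposed new method). The ligand may not discriminate the two faces of the methyl-bearing allyl terminus well enough, or oxygen attack may drift to the CH2 terminus, or the exocyclic double bond may migrate into the ring. The fallback uses known chemistry; it sets out from 3 and comes back at 9. The established racemic carbonylative annulation of 3 with 4 and 5 (Pd(OAc)2, dppb, iPr2NEt, CO 20 atm, benzene, 100 °C) would give racemic 5,7-dimethoxy-2-methyl-3-methylidene-4-oxo-3,4-dihydro-2H-chromene-8-carbaldehyde F1. Hydrogenation as in step 4 would give the racemic cis aldehyde F2, and the Wittig reaction of step 5 the racemic acrylate F3. The rhodium/(S)-BINAP addition of step 6 then sets the benzylic centre R in both enantiomers, so 9 forms together with its (2R,3S) diastereomer, methyl (3R)-3-[(2R,3S)-5,7-dimethoxy-2,3-dimethyl-4-oxo-3,4-dihydro-2H-chromen-8-yl]-3-phenylpropanoate F4. The two diastereomers are separated by preparative HPLC, at the cost of half the material.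

2. Step 6. The twisted, di-ortho-oxygenated β-aryl acrylate may insert into the phenyl–rhodium bond so slowly that protodeboronation consumes the boronic acid, or the facial selectivity may be eroded. The fallback sets out from 7 and comes back at 9. PhTi(OiPr)3 (THF, −20 °C) adds to the aldehyde only and gives the diarylmethanol (2S,3R)-8-[hydroxy(phenyl)methyl]-5,7-dimethoxy-2,3-dimethyl-2,3-dihydro-4H-chromen-4-one F5 as a mixture of carbinol epimers. Catalytic TMSOTf (CH2Cl2, −78 °C) ionises it to the trioxygenated diarylmethyl cation, which is captured by 1-methoxy-1-(trimethylsilyloxy)ethene in a Mukaiyama-type benzylic substitution. A small nucleophile attacking a planar cation avoids the steric problem, but the product is 9 together with its benzylic epimer, methyl (3S)-3-[(2S,3R)-5,7-dimethoxy-2,3-dimethyl-4-oxo-3,4-dihydro-2H-chromen-8-yl]-3-phenylpropanoate F6, and the two are separated by preparative HPLC.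

3. Step 8. The hydrogen-bonded phenoxide may add slowly, and the tertiary aryl ether may ionise again on palladium, so that the material drifts to the linear O-prenyl ether or to C-allylation. The fallback sets out from 11 and comes back at 12. Copper-catalysed propargylic etherification with 3-chloro-3-methylbut-1-yne (CuCl2 1 mol %, DBU, MeCN, 0 °C) forms the tertiary ether irreversibly, giving methyl (3R)-3-[(2S,3R)-7-methoxy-2,3-dimethyl-5-(2-methylbut-3-yn-2-yloxy)-4-oxo-3,4-dihydro-2H-chromen-8-yl]-3-phenylpropanoate F7. Semihydrogenation of the alkyne (H2, Pd/CaCO3 poisoned with Pb(OAc)2, quinoline, EtOAc) then gives 12.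

**Further compounds**

F1 | step 3 | racemic 5,7-dimethoxy-2-methyl-3-methylidene-4-oxo-3,4-dihydro-2H-chromene-8-carbaldehyde | COc1cc(OC)c2c(c1C=O)OC(C)C(=C)C2=O
F2 | step 3 | racemic cis-5,7-dimethoxy-2,3-dimethyl-4-oxo-3,4-dihydro-2H-chromene-8-carbaldehyde (7 and its enantiomer; the (2R,3S) half is drawn) | COc1cc(OC)c2c(c1C=O)O[C@H](C)[C@H](C)C2=O
F3 | step 3 | racemic methyl (2E)-3-(cis-5,7-dimethoxy-2,3-dimethyl-4-oxo-3,4-dihydro-2H-chromen-8-yl)prop-2-enoate (8 and its enantiomer; the (2R,3S) half is drawn) | COC(=O)/C=C/c1c(OC)cc(OC)c2c1O[C@H](C)[C@H](C)C2=O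
F4 | step 3 | methyl (3R)-3-[(2R,3S)-5,7-dimethoxy-2,3-dimethyl-4-oxo-3,4-dihydro-2H-chromen-8-yl]-3-phenylpropanoate | COc1cc(OC)c2c(c1[C@H](CC(=O)OC)c1ccccc1)O[C@H](C)[C@H](C)C2=O
F5 | step 6 | (2S,3R)-8-[hydroxy(phenyl)methyl]-5,7-dimethoxy-2,3-dimethyl-2,3-dihydro-4H-chromen-4-one (both carbinol epimers) | COc1cc(OC)c2c(c1C(O)c1ccccc1)O[C@@H](C)[C@@H](C)C2=O
F6 | step 6 | methyl (3S)-3-[(2S,3R)-5,7-dimethoxy-2,3-dimethyl-4-oxo-3,4-dihydro-2H-chromen-8-yl]-3-phenylpropanoate | COc1cc(OC)c2c(c1[C@@H](CC(=O)OC)c1ccccc1)O[C@@H](C)[C@@H](C)C2=O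
F7 | step 8 | methyl (3R)-3-[(2S,3R)-7-methoxy-2,3-dimethyl-5-(2-methylbut-3-yn-2-yloxy)-4-oxo-3,4-dihydro-2H-chromen-8-yl]-3-phenylpropanoate | COc1cc(OC(C)(C)C#C)c2c(c1[C@H](CC(=O)OC)c1ccccc1)O[C@@H](C)[C@@H](C)C2=O
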